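The oak run starts with more starting material than the birch run, yet target appears in both at nearly the same molar pace.

| flask | starting material | second substrate | free enzyme | remark | time |
|---|---|---|---|---|---|
| birch | 0.050 M | 0.10 M | 5 µM | run made earlier |  |
| alder | 0.050 M | 0.10 M | 2.5 µM | run made earlier |  |
| cedar | 0.050 M | 0.10 M | 3.8 µM | run made earlier |  |
| oak | 0.075 M | 0.10 M | 5 µM | run made earlier |  |
| spring | 0.050 M (fed, over 40 min) | 0.100 M | 5.0 µM | all else is in the flask from the start; the feed brings no volume worth counting | 50 min |
| midnight | 0.050 M | 0.100 M | 5.0 µM | everything together at the start | 50 min |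
| dawn | 0.050 M | 0.100 M (fed, over 40 min) | 5.0 µM | all else is in the flask from the start; the feed brings no volume worth counting | 50 min |
| dusk | 0.050 M | 0.100 M (in portions, 3, over 40 min) | 5.0 µM | first portion at the start, last at 40 min | 50 min |

| run | time / min | target / % | starting material / % |
|---|---|---|---|
| birch | 4.00 | 4.7 | 95.6 |
| birch | 10.0 | 13.0 | 90.2 |
| birch | 20.0 | 22.9 | 77.0 |
| birch | 30.0 | 32.9 | 64.8 |
| alder | 5.00 | 3.3 | 96.4 |
| alder | 15.0 | 7.2 | 91.0 |
| alder | 25.0 | 14.6 | 85.7 |
| alder | 40.0 | 23.1 | 76.8 |
| cedar | 10.0 | 7.7 | 90.5 |
| cedar | 20.0 | 16.9 | 82.5 |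
| cedar | 30.0 | 24.9 | 74.9 |
| cedar | 40.0 | 34.5 | 66.2 |
| oak | 10.0 | 7.3 | 91.9 |
| oak | 20.0 | 16.3 | 84.9 |
| oak | 30.0 | 22.2 | 77.6 |
| oak | 40.0 | 29.8 | 71.3 |

(standard deviation of a reading: 1 percentage point)

- what was read earlier has a scatter of 1 percentage point, one standard deviation

1. the best flask by amount of target, in percent of the starting material charged; "all alike" if 1.5 percentage points covers them all (spring / midnight / dawn / dusk / all alike)
2. amount of target at the end, in percent of the starting material charged, spring
3. amount of target at the end, in percent of the starting material charged, midnight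
4. amount of target at the end, in percent of the starting material charged, dawn
5. amount of target at the end, in percent of the starting material charged, dusk

Up to their last readings, the two paces stand as follows:

pace, birch = 5.48 × 10⁻⁴ M min⁻¹
pace, oak = 5.59 × 10⁻⁴ M min⁻¹

A rate that ignores c(starting material) is zero order in it. Alder, with less free enzyme, runs slower, and in step with that enzyme. One constant therefore carries these runs: the turnover number, the pace per free enzyme charged.

birch: 110 min⁻¹
cedar: 113 min⁻¹
alder: 116 min⁻¹

The crossing to watch is the run-out time: the charge of starting material divided by turnover times free enzyme. In this zero-order view, target grows with the clock below that time, and beyond it the charge caps the target.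

run-out time, midnight = 91.2 min

Midnight stops earlier, so my own reckoning gives it 54.8%. Spring's feed of 0.00125 M min⁻¹ exceeds the pace, so I expect spring to lag midnight slightly. For dawn and dusk I commit to no number: birch, alder, cedar and oak each began with 0.10 M of second substrate.

The forecast names midnight as best, with 54% for spring, 55% for midnight, 50% for dawn and 52% for dusk; of the last two it says “both probably lag slightly”.

The flasks give 52.9% for spring, 55.0% for midnight, 38.9% for dawn and 39.9% for dusk, so midnight leads.

    second substrate + loaded enzyme ⇌ second complex (K = 9.70 L mol⁻¹, k = 3.30 × 10⁵ L mol⁻¹ min⁻¹)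
    second complex → free enzyme + target (k = 270 min⁻¹)
    first complex → loaded enzyme + first product (k = 1300 min⁻¹)
    starting material + free enzyme ⇌ first complex (K = 390 L mol⁻¹, k = 4.80 × 10⁵ L mol⁻¹ min⁻¹)

Spring, with a mean c(starting material) of 0.0145 M over its first 40 min, averaged a turnover of 106 min⁻¹ over its whole 50 min, while dawn, with a mean c(second substrate) of 0.0447 M over its first 40 min, averaged 77.8 min⁻¹ over its whole 50 min and ended 11 percentage points below the forecast. The neighbour of midnight charged with 1.2 × 10⁻⁵ M of free enzyme has a reckoned run-out time of 38.0 min, shorter than its 50 min, and it ends with target at 100% and starting material at 0%.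

The numbers in the tables come from a simulation with made-up constants, noise included.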